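By 6.00 h the north-east run has turned a larger fraction of its charge into product than the east run, 38.2% against 30.6%, although the east run was charged with more substrate.

common to all: partner 0.215 M; free catalyst 0.43 mM
- north-east: substrate 0.021 M; run made earlier
- east: substrate 0.032 M; run made earlier
- flask: substrate 0.043 M

| run | time / h | product / % | substrate / % |
|---|---|---|---|
| north-east | 0.500 | 4.2 | 97.8 |
| north-east | 0.833 | 4.4 | 91.9 |
| north-east | 1.50 | 10.6 | 88.8 |
| north-east | 3.00 | 18.8 | 79.5 |
| north-east | 6.00 | 38.2 | 61.0 |
| east | 0.500 | 2.9 | 96.7 |
| east | 0.833 | 4.8 | 94.4 |
| east | 1.50 | 8.3 | 93.0 |
| east | 3.00 | 16.8 | 84.0 |
| east | 6.00 | 30.6 | 69.4 |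

(standard deviation of a reading: 1 percentage point)

- the analysis behind the earlier runs scatters by 1 percentage point, standard deviation
- no earlier run changes the charge of free catalyst; that part of a forecast is a guess
- no earlier run changes the charge of partner; that part of a forecast is a guess

* factor on the rate of making product when 20% of the substrate are converted if partner is charged twice over
* factor on the rate when 20% of the substrate are converted if free catalyst is charged at 0.040 mM instead

Keep the books on substrate, the limiting reagent, since the flask holds partner at 5.00 times the substrate charge. If each catalyst binds one substrate, catalyst can hold 1.00% of the flask's charge. At 6.00 h, product and substrate add up to 99.2% in the north-east run and 100% in the east run, so within the scatter the books close on two entries.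

Now multiply each product fraction by its charge. The apparent order in substrate, the logarithm of the rate factor over the logarithm of the charge factor, reads 0.473. Carried from the east run to the flask, that order gives a rate of 0.0437 /h as a fraction of the charge. My books for the flask at 6.00 h therefore show 26.2% product and 73.8% substrate. No run varies partner or free catalyst, so I guess: the same order in partner gives 1.39, and proportion in catalyst gives 0.0930.

The forecast gives 1.5 and 0.1, holding that “the rate should scale about linearly” in catalyst.

The flask gives 1.28 and 0.118.

    catalyst intermediate D ⇌ free catalyst + product (K = 0.390 M, k = 46.0 /h)
    substrate + free catalyst ⇌ catalyst intermediate A (K = 8.30 /M, k = 3200 /M/h)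
    catalyst intermediate C → catalyst intermediate D (k = 52.0 /h)
    partner + catalyst intermediate A → catalyst intermediate B (k = 190 /M/h)
    catalyst intermediate B → by-product + catalyst intermediate C (k = 120 /h)
    2 catalyst intermediate D ⇌ resting dimer, settled at all times (K = 26000 /M)

At 6.00 h the flask's books read 26.9% product and 72.6% substrate, and at 20% conversion its rate is 0.0434 /h as a fraction of its charge, against my 0.0437 /h. The same rule on the flask with twice the partner gives an average order of 0.352 over the doubling, below 0.473. At the flask's own charge and 20% conversion, the apparent order in partner is 0.46. The reverse step, catalyst intermediate A to substrate + free catalyst, has the largest single effect on that order among the proven ones: without that step, the order reads 0.12.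

The readings stem from a simulated flask for substances that don't exist, noise included.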